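**Retrosynthetic overview**
- The target is cut at the ring B benzyl ester (hydrogenolysis, last step) and at a 1,3-dithiane that masks the side-chain ketone.
- The depside C–O bond is cut into a ring A dithiane acid and benzyl 2,4-dihydroxy-6-propylbenzoate.
- The ring A acid is traced back through its keto acid to 8-hydroxy-6-methoxy-3-propylisocoumarin.
- Key C–C disconnection, aryl C6–CH2: the ortho C–H of 2-hydroxy-4-methoxybenzoic acid serves as a rhodium-bound aryl nucleophile, and an α-oxo carbene from a butanoyl sulfoxonium ylide serves as an enolonium equivalent, so both carbons react with reversed polarity.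
- Both benzene rings are bought; the only ring formed is the pyranone of the isocoumarin (step 2), opened again in step 3.

Assumption: the target has no stereocentre or stereogenic double bond, so the single enantiomer asked for is simply the achiral compound, and 2,4-dihydroxy-6-propylbenzoic acid (divarinic acid) is taken as purchasable.

**Step 1**
Reactants: 1 butanoyl chloride; 2 trimethylsulfoxonium iodide
Product: 4 the sulfoxonium ylide 1-[dimethyl(oxo)-λ6-sulfanylidene]pentan-2-one, via dimethylsulfoxonium methylide 3 (not isolated)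
Conditions: 2 (3.0 equiv), KOC(CH3)3 (3.0 equiv), THF, reflux, 2 h; then 1 (1.0 equiv), 0 °C to rt
Reagents that add atoms: none
Why: Methylide 3 is C-acylated by 1 and a second equivalent of 3 removes the now acidic α-proton, giving the stabilised, bench-stable β-keto sulfoxonium ylide (Corey–Chaykovsky-type ylide acylation).

**Step 2**
Reactants: 5 4-methoxysalicylic acid (2-hydroxy-4-methoxybenzoic acid); 4 the sulfoxonium ylide
Product: 7 the isocoumarin 8-hydroxy-6-methoxy-3-propyl-1H-isochromen-1-one, via 2-hydroxy-4-methoxy-6-(2-oxopentyl)benzoic acid 6 (not isolated)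
Conditions: [(C5Me5)RhCl2]2 (4 mol%), AgSbF6 (16 mol%), CH3CO2Na (0.5 equiv), 4 (1.5 equiv, added in portions), (CF3)2CHOH, 80 °C, 16 h
Reagents that add atoms: none
Why: Carboxylate-directed C–H activation at trivalent rhodium makes C6 of 5 (ortho to the acceptor CO2H, natively an electrophilic site) an aryl–rhodium nucleophile, while loss of dimethyl sulfoxide from 4 gives an α-oxo rhodium carbene that acts as an enolonium (α-keto cation) equivalent at a carbon that is natively an enolate donor; migratory insertion and protonolysis forge the aryl–CH2 bond to give 6, which lactonises in the hot acidic fluoroalcohol to 7 (C–H activation/carbene insertion/annulation of benzoic acids with sulfoxonium ylides, here risked on an unprotected salicylic acid to save two protecting-group steps); no stereocentre is formed.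

**Step 3**
Reactants: 7 the isocoumarin
Product: 6 the keto acid 2-hydroxy-4-methoxy-6-(2-oxopentyl)benzoic acid
Conditions: 2 M aqueous KOH, THF, 50 °C, 2 h; then 1 M HCl to pH 3 at 0 °C, extract, use crude at once
Reagents that add atoms: water, O
Why: Saponification of the enol lactone: hydroxide adds to C1, the enolate leaving group becomes the ketone and the carboxylate/phenoxide dianion cannot re-close, so cold acidification releases 6, which is carried on immediately because acid or heat returns it to 7.

**Step 4**
Reactants: 6 the keto acid; 8 propane-1,3-dithiol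
Product: 9 the dithiane acid 2-hydroxy-4-methoxy-6-[(2-propyl-1,3-dithian-2-yl)methyl]benzoic acid
Conditions: 8 (2.0 equiv), BF3·OEt2 (2.5 equiv), CH2Cl2, 0 °C, 2 h
Reagents that add atoms: none
Why: Lewis-acid thioketalisation of the unhindered dialkyl ketone is fast at 0 °C and should outrun dehydrative relactonisation, and the dithiane removes the enolisable carbonyl that would otherwise capture the activated carboxyl as isocoumarin 7 during step 6.

**Step 5**
Reactants: 10 divarinic acid (2,4-dihydroxy-6-propylbenzoic acid); 11 benzyl bromide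
Product: 12 benzyl 2,4-dihydroxy-6-propylbenzoate
Conditions: KHCO3 (1.1 equiv), DMF, rt, 16 h
Reagents that add atoms: none
Why: Hydrogencarbonate deprotonates only the carboxylic acid, so SN2 O-alkylation gives the benzyl ester with both phenols free, and room temperature avoids decarboxylation of the β-resorcylic acid (carboxylate alkylation).

**Step 6**
Reactants: 9 the dithiane acid; 12 benzyl 2,4-dihydroxy-6-propylbenzoate
Product: 14 benzyl 2-hydroxy-4-({2-hydroxy-4-methoxy-6-[(2-propyl-1,3-dithian-2-yl)methyl]benzoyl}oxy)-6-propylbenzoate, via acyl trifluoroacetate 13 (not isolated)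
Conditions: (CF3CO)2O (6 equiv), toluene, rt, 3 h; aqueous NaHCO3 work-up
Reagents that add atoms: trifluoroacetic anhydride, O=C(OC(=O)C(F)(F)F)C(F)(F)F (its CF3CO group sits in 13 only)
Why: Trifluoroacetic anhydride turns the hindered salicylic acid into mixed anhydride 13, which acylates the free 4-OH of 12 in preference to its hydrogen-bonded 2-OH and to the chelated 2-OH of 9 (mixed-anhydride depside esterification), the thioketal being inert to the acidic medium.

**Step 7**
Reactants: 14 the dithiane depside benzyl ester
Product: 15 benzyl 2-hydroxy-4-{[2-hydroxy-4-methoxy-6-(2-oxopentyl)benzoyl]oxy}-6-propylbenzoate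
Conditions: MeI (10 equiv), CaCO3 (5 equiv), MeCN–H2O 9:1, 45 °C, 12 h
Reagents that add atoms: water, O
Why: S-Methylation turns a thioketal sulfur into a sulfonium leaving group, water adds to the resulting thionium ion and the carbonate-buffered medium releases the ketone without cleaving the aryl ester (alkylative dethioketalisation).

**Step 8**
Reactants: 15 the keto depside benzyl ester
Product: 16 2-hydroxy-4-{[2-hydroxy-4-methoxy-6-(2-oxopentyl)benzoyl]oxy}-6-propylbenzoic acid (target)
Conditions: H2 (1 atm), 10% Pd/C, EtOAc, rt, 2 h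
Reagents that add atoms: none
Why: Hydrogenolysis of the benzyl ester in a neutral solvent frees the ring B carboxylic acid while the dialkyl ketone, the aryl ester and the methyl ether are untouched (catalytic hydrogenolysis), and the neutral conditions avoid the acid- or base-induced collapse of the product to isocoumarin 7.

**Compound list**
1 | butanoyl chloride | CCCC(=O)Cl | starting material
2 | trimethylsulfoxonium iodide | C[S+](C)(C)=O.[I-] | starting material
3 | dimethylsulfoxonium methylide | [CH2-][S+](C)(C)=O | intermediate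
4 | 1-[dimethyl(oxo)-λ6-sulfanylidene]pentan-2-one | CCCC(=O)C=S(C)(C)=O | intermediate
5 | 2-hydroxy-4-methoxybenzoic acid | COc1ccc(C(=O)O)c(O)c1 | starting material
6 | 2-hydroxy-4-methoxy-6-(2-oxopentyl)benzoic acid | CCCC(=O)Cc1cc(OC)cc(O)c1C(=O)O | intermediate
7 | 8-hydroxy-6-methoxy-3-propyl-1H-isochromen-1-one | CCCC1=Cc2cc(OC)cc(O)c2C(=O)O1 | intermediate
8 | propane-1,3-dithiol | SCCCS | starting material
9 | 2-hydroxy-4-methoxy-6-[(2-propyl-1,3-dithian-2-yl)methyl]benzoic acid | CCCC1(Cc2cc(OC)cc(O)c2C(=O)O)SCCCS1 | intermediate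
10 | 2,4-dihydroxy-6-propylbenzoic acid | CCCc1cc(O)cc(O)c1C(=O)O | starting material
11 | benzyl bromide | BrCc1ccccc1 | starting material
12 | benzyl 2,4-dihydroxy-6-propylbenzoate | CCCc1cc(O)cc(O)c1C(=O)OCc1ccccc1 | intermediate
13 | 2-hydroxy-4-methoxy-6-[(2-propyl-1,3-dithian-2-yl)methyl]benzoic trifluoroacetic anhydride | CCCC1(Cc2cc(OC)cc(O)c2C(=O)OC(=O)C(F)(F)F)SCCCS1 | intermediate
14 | benzyl 2-hydroxy-4-({2-hydroxy-4-methoxy-6-[(2-propyl-1,3-dithian-2-yl)methyl]benzoyl}oxy)-6-propylbenzoate | CCCC1(Cc2cc(OC)cc(O)c2C(=O)Oc2cc(O)c(C(=O)OCc3ccccc3)c(CCC)c2)SCCCS1 | intermediate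
15 | benzyl 2-hydroxy-4-{[2-hydroxy-4-methoxy-6-(2-oxopentyl)benzoyl]oxy}-6-propylbenzoate | CCCC(=O)Cc1cc(OC)cc(O)c1C(=O)Oc1cc(O)c(C(=O)OCc2ccccc2)c(CCC)c1 | intermediate
16 | 2-hydroxy-4-{[2-hydroxy-4-methoxy-6-(2-oxopentyl)benzoyl]oxy}-6-propylbenzoic acid | CCCC(=O)Cc1cc(OC)cc(O)c1C(=O)Oc1cc(O)c(C(=O)O)c(CCC)c1 | target

**Step count and risks**
Total step count: 8. Longest linear sequence: 7 (steps 1, 2, 3, 4, 6, 7, 8); step 5 is a one-step branch.

Most likely to fail, step 2 (key C–H annulation). The free ortho-phenol may chelate rhodium, the acid may O-alkylate the protonated ylide, or the electron-rich acid may decarboxylate. The fallback replaces the C–H step by an acyl-anion alkylation; it sets out from 8 and comes back at 9, bypassing steps 3 and 4. Dithiol 8 is condensed with butanal (BF3·OEt2, CH2Cl2, 0 °C) to 2-propyl-1,3-dithiane F1. Commercial 2-hydroxy-4-methoxy-6-methylbenzoic acid is closed with acetone, (CF3CO)2O and CF3CO2H to 7-methoxy-2,2,5-trimethyl-4H-1,3-benzodioxin-4-one F2. This is brominated at the benzylic position (N-bromosuccinimide, AIBN, PhCF3, 80 °C) to 5-(bromomethyl)-7-methoxy-2,2-dimethyl-4H-1,3-benzodioxin-4-one F3. Lithiated F1 (C4H9Li, THF, −30 °C) is alkylated by F3 at −78 °C to 7-methoxy-2,2-dimethyl-5-[(2-propyl-1,3-dithian-2-yl)methyl]-4H-1,3-benzodioxin-4-one F4. KOH in DMSO–water at 80 °C then opens the acetonide to 9.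

Second, step 4 (thioketalisation of the free keto acid). Under the Lewis acid the keto acid may dehydrate back to 7 faster than it is thioketalised. The fallback masks the ketone at the ester stage, where lactonisation is no longer possible; it sets out from 6 and comes back at 9. Keto acid 6 is methylated with trimethylsilyldiazomethane (toluene–MeOH, 0 °C) to methyl 2-hydroxy-4-methoxy-6-(2-oxopentyl)benzoate F5. This is thioketalised with 8 and BF3·OEt2 to methyl 2-hydroxy-4-methoxy-6-[(2-propyl-1,3-dithian-2-yl)methyl]benzoate F6. The hindered ester is saponified (KOH, DMSO–water, 90 °C) to 9.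

Third, step 7 (dethioketalisation on the depside). Prolonged warming with MeI may methylate a phenol, or the liberated β-keto aryl ester may expel ring B as isocoumarin 7. The fallback uses an oxidation–Pummerer sequence at low temperature instead of alkylative hydrolysis; it sets out from 14 and comes back at 15. One sulfur of 14 is oxidised (NaIO4, MeOH–H2O, 0 °C) to benzyl 2-hydroxy-4-({2-hydroxy-4-methoxy-6-[(1-oxido-2-propyl-1,3-dithian-2-yl)methyl]benzoyl}oxy)-6-propylbenzoate F7 (diastereomer mixture, no configuration assigned). The sulfoxide is then activated with (CF3CO)2O and 2,6-lutidine in MeCN at −40 °C and quenched with aqueous NaHCO3, which collapses it to ketone 15.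

**Further compounds**
F1 | step 2 | 2-propyl-1,3-dithiane | CCCC1SCCCS1
F2 | step 2 | 7-methoxy-2,2,5-trimethyl-4H-1,3-benzodioxin-4-one | COc1cc(C)c2C(=O)OC(C)(C)Oc2c1
F3 | step 2 | 5-(bromomethyl)-7-methoxy-2,2-dimethyl-4H-1,3-benzodioxin-4-one | COc1cc(CBr)c2C(=O)OC(C)(C)Oc2c1
F4 | step 2 | 7-methoxy-2,2-dimethyl-5-[(2-propyl-1,3-dithian-2-yl)methyl]-4H-1,3-benzodioxin-4-one | CCCC1(Cc2cc(OC)cc3OC(C)(C)OC(=O)c23)SCCCS1
F5 | step 4 | methyl 2-hydroxy-4-methoxy-6-(2-oxopentyl)benzoate | CCCC(=O)Cc1cc(OC)cc(O)c1C(=O)OC
F6 | step 4 | methyl 2-hydroxy-4-methoxy-6-[(2-propyl-1,3-dithian-2-yl)methyl]benzoate | CCCC1(Cc2cc(OC)cc(O)c2C(=O)OC)SCCCS1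
F7 | step 7 | benzyl 2-hydroxy-4-({2-hydroxy-4-methoxy-6-[(1-oxido-2-propyl-1,3-dithian-2-yl)methyl]benzoyl}oxy)-6-propylbenzoate (diastereomer mixture) | CCCC1(Cc2cc(OC)cc(O)c2C(=O)Oc2cc(O)c(C(=O)OCc3ccccc3)c(CCC)c2)S(=O)CCCS1
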